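Readings and results were generated by integration with constants of no real substance; noise was put on by code.

I had to decide whether to charge Tuesday's flask with 200 mM of starting material against 96.0 mM of partner, so I kept books on the earlier runs.

| flask | starting material | partner | time |
|---|---|---|---|
| Wednesday's | 80.0 mM | 96.0 mM |  |
| Saturday's | 48.0 mM | 64.0 mM |  |
| Thursday's | 120 mM | 96.0 mM |  |
| Sunday's | 80.0 mM | 140 mM |  |
| Tuesday's | 200 mM | 96.0 mM | 92 h |

| run | time / h | [target] / mM |
|---|---|---|
| Wednesday's run | 3.7 | 1.42 |
| Wednesday's run | 5.8 | 1.94 |
| Wednesday's run | 9.2 | 3.58 |
| Wednesday's run | 15 | 6.91 |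
| Wednesday's run | 23 | 10.36 |
| Wednesday's run | 37 | 14.13 |
| Wednesday's run | 58 | 17.16 |
| Wednesday's run | 92 | 17.91 |
| Saturday's run | 3.7 | 0.67 |
| Saturday's run | 5.8 | 0.55 |
| Saturday's run | 9.2 | 1.73 |
| Saturday's run | 15 | 2.97 |
| Saturday's run | 23 | 4.82 |
| Saturday's run | 37 | 7.12 |
| Saturday's run | 58 | 8.56 |
| Saturday's run | 92 | 9.08 |
| Thursday's run | 3.7 | 1.16 |
| Thursday's run | 5.8 | 2.43 |
| Thursday's run | 9.2 | 5.65 |
| Thursday's run | 15 | 9.80 |
| Thursday's run | 23 | 14.46 |
| Thursday's run | 37 | 19.42 |
| Thursday's run | 58 | 22.92 |
| Thursday's run | 92 | 24.69 |
| Sunday's run | 3.7 | 1.25 |
| Sunday's run | 5.8 | 2.74 |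
| Sunday's run | 9.2 | 5.21 |
| Sunday's run | 15 | 9.36 |
| Sunday's run | 23 | 12.89 |
| Sunday's run | 37 | 17.69 |
| Sunday's run | 58 | 20.59 |
| Sunday's run | 92 | 22.65 |

(scatter of a reading: 0.2 mM)

- order of the initial rate in [starting material], near the charge of the Wednesday's run, the rate being that where two percent of its starting material are target (one fixed amount of target, the same in the runs compared)
- order of the initial rate in [partner], near the charge of the Wednesday's run, the rate being that where two percent of its starting material are target
- target in the Tuesday's run at 92 h, as a share of the starting material charged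

- Overall: starting material + partner -> target.
- Constant volume, constant temperature.
- "The second partner" is partner.
- An order is taken over about fifteen percent of the charge, up and down.

Each turnover takes one starting material and one partner into one target. In Wednesday's run starting material was the limiting reagent, so I opened the ledger there. The first entry was 17.91 mM of target at 92 h. Partner was debited by the same amount, which left 78.1 mM of it, more than the 62.1 mM of starting material not booked as target. Wednesday's 22.4 % is my arrival share, the target at 92 h over the starting material charged.

Thursday's run, with more starting material, read 20.6 %, lower than Wednesday's. Sunday's run, with more partner, read 28.3 %, higher than Wednesday's. I carried the Wednesday-to-Thursday slope straight on to Tuesday's charge, which gave my own share of 17.0 %. In Tuesday's flask partner is the smaller charge, and that estimated share books 34.0 mM of its 96.0 mM as target, which in my reckoning closes the ledger with 62.0 mM of partner not booked as target.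

The forecast gave orders of 0.9 in starting material and 0.85 in partner, and a Tuesday share of 18 %, above my figure. Of the plateaus it said: “This suggests an equilibrium limit.” The flask gave orders of 0.71 and 0.60, both lower than forecast, and a share of 17.4 %, which agrees with the forecast within the margin.

    starting material → intermediate (0.02776 h⁻¹)
    intermediate + partner → target (0.8568 M⁻¹ h⁻¹)
    intermediate → side product (0.1069 h⁻¹)
    starting material → decomposed substrate (0.01264 h⁻¹)
    2 starting material → homo dimer (0.1098 M⁻¹ h⁻¹)

Tuesday's arrival share of 17.4 % stands below Wednesday's 22.4 %, and it debits 34.8 mM of partner. In Tuesday's run starting material also pairs with itself into homo dimer, and that path lowers the share. At Tuesday's charge, at the start, that step removes starting material at a fractional rate of 0.0439 h⁻¹, faster than the 0.0278 h⁻¹ of the step to intermediate. Tuesday's run without that path has an arrival share of 23.8 %, higher by 6.4 percentage points.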